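**Retrosynthetic overview**

- Target 20 ⇐ MOM cleavage ⇐ (3R)-ketone 19 ⇐ enantioselective decarboxylative protonation (sets C3) ⇐ racemic allyl 4-oxochromane-3-carboxylate 18.
- 18 ⇐ key annulation: formaldehyde is stitched between C3 and C8a of the open-chain β-keto ester 16 (aldol C2–C3, then ring C closed by O1–C8a with loss of fluoride); the allyl ester is a temporary activating group that leaves as CO2 in the stereo-defining step.
- Enabling feature: C8a of ring A is ortho to the C4 carbonyl and meta to both ring-A oxygens (on C5 and C7), so attack of O1 at C8a is a conjugate addition to the aryl ketone that no oxygen donor opposes; C3, flanked by the C4 carbonyl and ring B, is the acidic carbon that takes up C2.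
- 16 ⇐ aldol/oxidation (C3–C4) of allyl arylacetate 9 and aldehyde 13; 9 ⇐ chromene aldehyde 5 (propargyl ether Claisen cascade on 2,4-dihydroxybenzaldehyde); 13 ⇐ 5-fluorobenzene-1,3-diol.
- Ring order: aromatic rings A and B are bought as phenols, the dimethylpyran ring D on ring B is formed first, ring C is formed last.

Key step: step 10

Assumption: the ligand in step 11 is written as the (S)-antipode; because the proton donor can change the sense of this protonation, the antipode that delivers (3R) is to be confirmed on a first small run and the mirror-image ligand used if needed.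

**Route**

Step 1
Reactants: 1 2,4-dihydroxybenzaldehyde
Product: 2 2-hydroxy-4-(methoxymethoxy)benzaldehyde
Conditions: MOMCl (1.1 equiv), K2CO3, acetone, 0 to 25 °C
Reagents that add atoms: chloromethyl methyl ether (MOMCl), COCCl
Why: Williamson-type O-alkylation should occur only at the 4-hydroxyl, because the 2-hydroxyl is tied up in a hydrogen bond to the aldehyde and is the weaker nucleophile.

Step 2
Reactants: 2 2-hydroxy-4-(methoxymethoxy)benzaldehyde
Product: 3 4-(methoxymethoxy)-2-[(2-methylbut-3-yn-2-yl)oxy]benzaldehyde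
Conditions: 3-chloro-3-methylbut-1-yne (3 equiv), K2CO3, KI (cat.), CuI (cat.), DMF, 65 °C
Reagents that add atoms: 3-chloro-3-methylbut-1-yne, CC(C)(Cl)C#C
Why: copper-assisted propargylic etherification of the remaining phenol is the standard entry to aryl 1,1-dimethylpropargyl ethers and should also engage the chelated hydroxyl on heating with excess chloride.

Step 3
Reactants: 3 4-(methoxymethoxy)-2-[(2-methylbut-3-yn-2-yl)oxy]benzaldehyde
Product: 5 5-(methoxymethoxy)-2,2-dimethyl-2H-chromene-8-carbaldehyde, via allenyl phenol 4 (not isolated)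
Conditions: o-xylene, 145 °C
Reagents that add atoms: none
Why: aromatic propargyl Claisen rearrangement ([3,3] shift to the only free ortho carbon) gives allenyl phenol 4, which closes ring D by 1,5-hydrogen shift and oxa-6π electrocyclization, so the ring oxygen ends up ortho to the formyl-bearing carbon as the target requires; no stereocentre is formed.

Step 4
Reactants: 5 5-(methoxymethoxy)-2,2-dimethyl-2H-chromene-8-carbaldehyde
Product: 7 2-[5-(methoxymethoxy)-2,2-dimethyl-2H-chromen-8-yl]acetonitrile, via N-formyl vinyl sulfone 6 (not isolated)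
Conditions: TosMIC (1.2 equiv), t-BuOK (2.4 equiv), DME, −35 °C; then MeOH, 65 °C
Reagents that add atoms: p-toluenesulfonylmethyl isocyanide (TosMIC), [C-]#[N+]CS(=O)(=O)c1ccc(C)cc1
Why: van Leusen reductive cyanation, in which the TosMIC anion adds to the aldehyde, the oxazoline opens to 6, and methanolysis of the formyl group with loss of sulfinate gives the one-carbon-homologated nitrile under purely basic conditions that spare the MOM ether and the chromene.

Step 5
Reactants: 7 2-[5-(methoxymethoxy)-2,2-dimethyl-2H-chromen-8-yl]acetonitrile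
Product: 9 allyl 2-[5-(methoxymethoxy)-2,2-dimethyl-2H-chromen-8-yl]acetate, via potassium arylacetate 8 (not isolated)
Conditions: KOH (1.5 equiv), EtOH/H2O 3:1, 85 °C; evaporate; then allyl bromide, DMF, 25 °C
Reagents that add atoms: potassium hydroxide, [K+].[OH-]; water, O; allyl bromide, C=CCBr
Why: base hydrolysis of the nitrile followed by SN2 O-alkylation of the carboxylate installs the allyl ester without any acidic stage, so the MOM ether and the chromene should survive.

Step 6
Reactants: 10 5-fluorobenzene-1,3-diol
Product: 12 2-fluoro-4,6-dihydroxybenzaldehyde, via aryl iminium chloride 11 (not isolated)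
Conditions: POCl3 (1.2 equiv), DMF (1.5 equiv), MeCN, 0 to 25 °C; then H2O, 50 °C
Reagents that add atoms: N,N-dimethylformamide, CN(C)C=O; water, O
Why: Vilsmeier–Haack formylation should occur para to one hydroxyl and ortho to the other and to fluorine, as resorcinol itself reacts, and not at the crowded carbon between the two hydroxyls; hydrolysis of 11 then frees the aldehyde.

Step 7
Reactants: 12 2-fluoro-4,6-dihydroxybenzaldehyde
Product: 13 2-fluoro-4,6-bis(methoxymethoxy)benzaldehyde
Conditions: MOMCl (3 equiv), K2CO3 (4 equiv), acetone, 56 °C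
Reagents that add atoms: chloromethyl methyl ether (MOMCl), COCCl
Why: exhaustive Williamson-type O-alkylation, in which excess reagent and heating also cap the chelated ortho-hydroxyl; MOM is chosen because it survives every basic step and is removed at the end without a reductant that would touch the chromene.

Step 8
Reactants: 9 allyl 2-[5-(methoxymethoxy)-2,2-dimethyl-2H-chromen-8-yl]acetate; 13 2-fluoro-4,6-bis(methoxymethoxy)benzaldehyde
Product: 15 allyl 3-[2-fluoro-4,6-bis(methoxymethoxy)phenyl]-3-hydroxy-2-[5-(methoxymethoxy)-2,2-dimethyl-2H-chromen-8-yl]propanoate (racemic mixture of diastereomers), via lithium enolate 14 (not isolated)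
Conditions: LiN(i-Pr)2 (1.1 equiv), THF, −78 °C; then 13, −78 °C; NH4Cl (aq.) at −78 °C
Reagents that add atoms: none
Why: directed aldol addition of the arylacetate lithium enolate to the non-enolizable aldehyde forms the C3–C4 bond, both new stereocentres being inconsequential because C4 is oxidized in step 9 and C3 is re-set in step 11, and the cold quench forestalls retro-aldol cleavage.

Step 9
Reactants: 15 allyl 3-[2-fluoro-4,6-bis(methoxymethoxy)phenyl]-3-hydroxy-2-[5-(methoxymethoxy)-2,2-dimethyl-2H-chromen-8-yl]propanoate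
Product: 16 allyl 3-[2-fluoro-4,6-bis(methoxymethoxy)phenyl]-2-[5-(methoxymethoxy)-2,2-dimethyl-2H-chromen-8-yl]-3-oxopropanoate (racemic)
Conditions: IBX (1.5 equiv), EtOAc, 75 °C
Reagents that add atoms: none
Why: IBX oxidation of the benzylic secondary alcohol should give the β-keto ester cleanly without touching the chromene olefin, the allyl ester or the MOM ethers.

Step 10
Reactants: 16 allyl 3-[2-fluoro-4,6-bis(methoxymethoxy)phenyl]-2-[5-(methoxymethoxy)-2,2-dimethyl-2H-chromen-8-yl]-3-oxopropanoate
Product: 18 allyl 5,7-bis(methoxymethoxy)-3-[5-(methoxymethoxy)-2,2-dimethyl-2H-chromen-8-yl]-4-oxochromane-3-carboxylate (racemic), via hydroxymethyl keto ester 17 (not isolated)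
Conditions: paraformaldehyde (5 equiv), Cs2CO3 (2 equiv), DMF, 25 °C then 70 °C
Reagents that add atoms: formaldehyde (from paraformaldehyde), C=O
Why: Carbonate forms the stabilized enolate of 16, which adds through C3 to formaldehyde (aldol hydroxymethylation) to give 17, whose alkoxide then adds to the fluorine-bearing C8a while the C4 carbonyl takes up the Meisenheimer charge and fluoride leaves (SNAr), so that C2–C3 and O1–C8a are made in one flask. The closest known reaction types are the base-mediated α-hydroxymethylation of β-keto esters and the intramolecular SNAr etherification of ortho-fluoroaryl ketones to chroman-4-ones, here run in tandem. Ring C is closed through the O1–C8a bond as a six-membered addition–elimination at an sp2 carbon (6-exo-trig with respect to the C8a–C8 bond). The quaternary C3 is formed racemic on purpose, since step 11 turns it into the C3–H centre under catalyst control. The step needs C- over O-hydroxymethylation and attack at one aryl site only: the single fluorine fixes the site, both ring-A oxygens are meta to C8a and so do not oppose the charge, and the ester on C3 excludes dehydration to an enone, Michael dimerization and epimerization. Retro-aldol only returns 16, which re-adds the excess formaldehyde, so the irreversible ring closure should drain the equilibrium.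

Step 11
Reactants: 18 allyl 5,7-bis(methoxymethoxy)-3-[5-(methoxymethoxy)-2,2-dimethyl-2H-chromen-8-yl]-4-oxochromane-3-carboxylate
Product: 19 (3R)-5,7-bis(methoxymethoxy)-3-[5-(methoxymethoxy)-2,2-dimethyl-2H-chromen-8-yl]chroman-4-one
Conditions: Pd2(dba)3 (5 mol %), (S)-(CF3)3-t-BuPHOX (12.5 mol %), Meldrum's acid (2.5 equiv), 1,4-dioxane, 40 °C
Reagents that add atoms: none
Why: palladium-catalysed decarboxylative asymmetric protonation, in which zerovalent palladium ionizes the allyl ester, loss of CO2 gives a PHOX-bound palladium enolate, and Meldrum's acid delivers the proton to one face of C3 (ligand control, setting 3R) and takes up the allyl group under neutral conditions in which the tertiary α-aryl ketone should not epimerize.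

Step 12
Reactants: 19 (3R)-5,7-bis(methoxymethoxy)-3-[5-(methoxymethoxy)-2,2-dimethyl-2H-chromen-8-yl]chroman-4-one
Product: 20 (3R)-5,7-dihydroxy-3-(5-hydroxy-2,2-dimethyl-2H-chromen-8-yl)chroman-4-one
Conditions: HCl (1.25 M in MeOH), 30 °C
Reagents that add atoms: none
Why: acid-catalysed acetal exchange (methanolysis of the three MOM ethers) frees the phenols under mild, non-basic conditions chosen because the C3–H centre is base-labile, and the 2,2-dimethylchromene should tolerate dilute methanolic acid.

**Compound list**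

1 | 2,4-dihydroxybenzaldehyde | O=Cc1ccc(O)cc1O | starting material
2 | 2-hydroxy-4-(methoxymethoxy)benzaldehyde | O=Cc1ccc(OCOC)cc1O | intermediate
3 | 4-(methoxymethoxy)-2-[(2-methylbut-3-yn-2-yl)oxy]benzaldehyde | O=Cc1ccc(OCOC)cc1OC(C)(C)C#C | intermediate
4 | 2-hydroxy-4-(methoxymethoxy)-3-(3-methylbuta-1,2-dien-1-yl)benzaldehyde (allenyl phenol) | O=Cc1ccc(OCOC)c(C=C=C(C)C)c1O | intermediate (not isolated)
5 | 5-(methoxymethoxy)-2,2-dimethyl-2H-chromene-8-carbaldehyde | CC1(C)C=Cc2c(OCOC)ccc(C=O)c2O1 | intermediate
6 | N-{2-[5-(methoxymethoxy)-2,2-dimethyl-2H-chromen-8-yl]-1-(4-methylbenzenesulfonyl)ethenyl}formamide (N-formyl vinyl sulfone) | O=CNC(=Cc1ccc(OCOC)c2C=CC(C)(C)Oc12)S(=O)(=O)c1ccc(C)cc1 | intermediate (not isolated)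
7 | 2-[5-(methoxymethoxy)-2,2-dimethyl-2H-chromen-8-yl]acetonitrile | N#CCc1ccc(OCOC)c2C=CC(C)(C)Oc12 | intermediate
8 | potassium 2-[5-(methoxymethoxy)-2,2-dimethyl-2H-chromen-8-yl]acetate | [K+].[O-]C(=O)Cc1ccc(OCOC)c2C=CC(C)(C)Oc12 | intermediate (not isolated)
9 | allyl 2-[5-(methoxymethoxy)-2,2-dimethyl-2H-chromen-8-yl]acetate | C=CCOC(=O)Cc1ccc(OCOC)c2C=CC(C)(C)Oc12 | intermediate
10 | 5-fluorobenzene-1,3-diol | Oc1cc(O)cc(F)c1 | starting material
11 | [(2-fluoro-4,6-dihydroxyphenyl)methylidene]dimethylammonium chloride | C[N+](C)=Cc1c(F)cc(O)cc1O.[Cl-] | intermediate (not isolated)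
12 | 2-fluoro-4,6-dihydroxybenzaldehyde | O=Cc1c(F)cc(O)cc1O | intermediate
13 | 2-fluoro-4,6-bis(methoxymethoxy)benzaldehyde | O=Cc1c(F)cc(OCOC)cc1OCOC | intermediate
14 | lithium enolate of 9 | [Li+].[O-]C(OCC=C)=Cc1ccc(OCOC)c2C=CC(C)(C)Oc12 | intermediate (not isolated)
15 | allyl 3-[2-fluoro-4,6-bis(methoxymethoxy)phenyl]-3-hydroxy-2-[5-(methoxymethoxy)-2,2-dimethyl-2H-chromen-8-yl]propanoate (racemic, both diastereomers) | C=CCOC(=O)C(c1ccc(OCOC)c2C=CC(C)(C)Oc12)C(O)c1c(F)cc(OCOC)cc1OCOC | intermediate
16 | allyl 3-[2-fluoro-4,6-bis(methoxymethoxy)phenyl]-2-[5-(methoxymethoxy)-2,2-dimethyl-2H-chromen-8-yl]-3-oxopropanoate (racemic) | C=CCOC(=O)C(c1ccc(OCOC)c2C=CC(C)(C)Oc12)C(=O)c1c(F)cc(OCOC)cc1OCOC | intermediate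
17 | allyl 3-[2-fluoro-4,6-bis(methoxymethoxy)phenyl]-2-(hydroxymethyl)-2-[5-(methoxymethoxy)-2,2-dimethyl-2H-chromen-8-yl]-3-oxopropanoate (racemic) | C=CCOC(=O)C(CO)(c1ccc(OCOC)c2C=CC(C)(C)Oc12)C(=O)c1c(F)cc(OCOC)cc1OCOC | intermediate (not isolated)
18 | allyl 5,7-bis(methoxymethoxy)-3-[5-(methoxymethoxy)-2,2-dimethyl-2H-chromen-8-yl]-4-oxochromane-3-carboxylate (racemic) | C=CCOC(=O)C1(c2ccc(OCOC)c3C=CC(C)(C)Oc23)COc2cc(OCOC)cc(OCOC)c2C1=O | intermediate
19 | (3R)-5,7-bis(methoxymethoxy)-3-[5-(methoxymethoxy)-2,2-dimethyl-2H-chromen-8-yl]chroman-4-one | CC1(C)C=Cc2c(OCOC)ccc([C@@H]3COc4cc(OCOC)cc(OCOC)c4C3=O)c2O1 | intermediate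
20 | (3R)-5,7-dihydroxy-3-(5-hydroxy-2,2-dimethyl-2H-chromen-8-yl)chroman-4-one | CC1(C)C=Cc2c(O)ccc([C@@H]3COc4cc(O)cc(O)c4C3=O)c2O1 | target

**Step count and risks**

Total step count: 12. Longest linear sequence: 10 steps (steps 1 to 5, then 8 to 12).

Step 10 is the most likely to fail. The stabilized enolate of 16 may remain the resting state, so that retro-aldol outruns attack of the scarce alkoxide on the electron-rich fluoroarene while formaldehyde is lost by disproportionation. The fallback sets out from 16 and comes back at 19. The allyl ester is removed by palladium-catalysed deallylative decarboxylation (Pd(OAc)2, PPh3, HCO2H, Et3N, THF) to give the deoxybenzoin 1-[2-fluoro-4,6-bis(methoxymethoxy)phenyl]-2-[5-(methoxymethoxy)-2,2-dimethyl-2H-chromen-8-yl]ethan-1-one F1. Claisen formylation (HCO2Et, NaH, THF, then DMF, 80 °C) gives the fully formed sodium enolate of the β-keto aldehyde, whose oxygen closes ring C by the same O1–C8a addition–elimination to give the isoflavone 5,7-bis(methoxymethoxy)-3-[5-(methoxymethoxy)-2,2-dimethyl-2H-chromen-8-yl]-4H-chromen-4-one F2. Conjugate reduction with LiBH(s-Bu)3 (THF, −78 °C) and O-acylation of the resulting enolate with allyl chloroformate gives the allyl enol carbonate allyl 5,7-bis(methoxymethoxy)-3-[5-(methoxymethoxy)-2,2-dimethyl-2H-chromen-8-yl]-2H-chromen-4-yl carbonate F3. Under the conditions of step 11, F3 should lose CO2 and be protonated to 19.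

Step 11 is the second risk. Facial discrimination in the protonation of the palladium enolate may be poor for a 3-aryl group that carries only one ortho substituent, or the sense may be opposite to the one wanted. The fallback sets out from 18 and comes back at 19. The ester is cleaved without a chiral ligand (Pd(OAc)2, PPh3, HCO2H, Et3N, THF) to the racemic ketone 5,7-bis(methoxymethoxy)-3-[5-(methoxymethoxy)-2,2-dimethyl-2H-chromen-8-yl]chroman-4-one F4. Asymmetric transfer hydrogenation with dynamic kinetic resolution (RuCl[(R,R)-TsDPEN](p-cymene), HCO2H/Et3N 5:2, 40 °C) should reduce the rapidly epimerizing ketone to the cis alcohol (3R,4R)-5,7-bis(methoxymethoxy)-3-[5-(methoxymethoxy)-2,2-dimethyl-2H-chromen-8-yl]chroman-4-ol F5, the catalyst fixing C4 and the cis preference fixing C3. Dess–Martin oxidation (NaHCO3-buffered, CH2Cl2, 0 °C) returns 19.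

Step 12 is the third risk. Acid-catalysed enolization may erode the configuration at C3, and the chromene may add methanol, before the last MOM ether is gone. The fallback sets out from 18 and comes back at 20. The MOM ethers are cleaved at the stage of 18, where C3 is quaternary and has no α-hydrogen through which to epimerize (HCl in MeOH, 30 °C), to give the triphenol ester allyl 5,7-dihydroxy-3-(5-hydroxy-2,2-dimethyl-2H-chromen-8-yl)-4-oxochromane-3-carboxylate F6. The decarboxylative asymmetric protonation of step 11 is then run last on F6, with Meldrum's acid in excess as both proton donor and allyl acceptor, so that the C3–H centre is created in the final, neutral operation and 20 is obtained directly.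

Further compounds
F1 | step 10 | 1-[2-fluoro-4,6-bis(methoxymethoxy)phenyl]-2-[5-(methoxymethoxy)-2,2-dimethyl-2H-chromen-8-yl]ethan-1-one | O=C(Cc1ccc(OCOC)c2C=CC(C)(C)Oc12)c1c(F)cc(OCOC)cc1OCOC
F2 | step 10 | 5,7-bis(methoxymethoxy)-3-[5-(methoxymethoxy)-2,2-dimethyl-2H-chromen-8-yl]-4H-chromen-4-one | CC1(C)C=Cc2c(OCOC)ccc(-c3coc4cc(OCOC)cc(OCOC)c4c3=O)c2O1
F3 | step 10 | allyl 5,7-bis(methoxymethoxy)-3-[5-(methoxymethoxy)-2,2-dimethyl-2H-chromen-8-yl]-2H-chromen-4-yl carbonate | C=CCOC(=O)OC1=C(c2ccc(OCOC)c3C=CC(C)(C)Oc23)COc2cc(OCOC)cc(OCOC)c21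
F4 | step 11 | 5,7-bis(methoxymethoxy)-3-[5-(methoxymethoxy)-2,2-dimethyl-2H-chromen-8-yl]chroman-4-one (racemic) | CC1(C)C=Cc2c(OCOC)ccc(C3COc4cc(OCOC)cc(OCOC)c4C3=O)c2O1
F5 | step 11 | (3R,4R)-5,7-bis(methoxymethoxy)-3-[5-(methoxymethoxy)-2,2-dimethyl-2H-chromen-8-yl]chroman-4-ol | CC1(C)C=Cc2c(OCOC)ccc([C@@H]3COc4cc(OCOC)cc(OCOC)c4[C@@H]3O)c2O1
F6 | step 12 | allyl 5,7-dihydroxy-3-(5-hydroxy-2,2-dimethyl-2H-chromen-8-yl)-4-oxochromane-3-carboxylate (racemic) | C=CCOC(=O)C1(c2ccc(O)c3C=CC(C)(C)Oc23)COc2cc(O)cc(O)c2C1=O
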